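The 2-aminoimidazole is disconnected at N3–C4. Its N1–C2(N)–N3 amidine unit is brought in as the exocyclic N–C3–N2 array of 3-amino-5-methyl-1,2,4-oxadiazole; the precursor is the Z-enaminone formed when this amine condenses at the aliphatic carbonyl of an aryl benzyl 1,3-diketone. Base then makes the enaminone carbon displace the ring oxygen at N2 (Boulton–Katritzky rearrangement): one operation trades the weak O1–N2 bond for N3–C4, closes the imidazole with aroyl on C4 and benzyl on C5, and unveils the amine as its acetamide. The aroyl group afterwards steers N1-methylation and is hydrogenolysed, together with the phenol benzyl ether, to the 4-methoxybenzyl group; the methylparabanic acid unit is attached last.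

Key step: step 6

Remark: in 9 and all later imidazoles N1 is the ring nitrogen next to C5 (the carbon carrying the trioxygenated benzyl group); 9 is a pair of fast-equilibrating NH tautomers drawn as the 1H form, 6 is drawn as the diketo form of its enol mixture, and 3 is racemic at sulfur with an alkene geometry that is erased in step 3.

Step 1
Reactants: 1 3-hydroxy-4,5-dimethoxybenzaldehyde
Product: 2 3-(benzyloxy)-4,5-dimethoxybenzaldehyde
Conditions: BnBr (1.1 equiv), K2CO3 (1.2 equiv), DMF, 60 °C
Reagents that add atoms: benzyl bromide, BrCc1ccccc1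
Why: Williamson ether synthesis, in which the phenoxide formed with K2CO3 displaces bromide from benzyl bromide (SN2) while the aldehyde and the methyl ethers are inert.

Step 2
Reactants: 2 3-(benzyloxy)-4,5-dimethoxybenzaldehyde
Product: 3 1-(benzyloxy)-2,3-dimethoxy-5-[2-(methylsulfanyl)-2-(methylsulfinyl)ethenyl]benzene
Conditions: CH3S(O)CH2SCH3 (1.2 equiv), benzyltrimethylammonium hydroxide (40% in MeOH, cat.), THF, reflux
Reagents that add atoms: methyl (methylsulfanyl)methyl sulfoxide, CSCS(C)=O
Why: Knoevenagel-type condensation, in which the carbanion of the sulfide/sulfoxide-flanked methylene adds to the non-enolisable aryl aldehyde and water is lost, a standard one-carbon homologation handle for aromatic aldehydes.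

Step 3
Reactants: 3 1-(benzyloxy)-2,3-dimethoxy-5-[2-(methylsulfanyl)-2-(methylsulfinyl)ethenyl]benzene
Product: 4 methyl 2-[3-(benzyloxy)-4,5-dimethoxyphenyl]acetate
Conditions: HCl (anhydrous) in MeOH, 0 °C to rt
Reagents that add atoms: methanol, CO
Why: Acid-catalysed methanolysis of the ketene dithioacetal S-oxide (C-protonation, addition of methanol to the thionium ion and Pummerer-type expulsion of both sulfur groups as dimethyl disulfide) should give the arylacetic ester, and an aryl benzyl ether tolerates HCl in methanol at room temperature.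

Step 4
Reactants: 4 methyl 2-[3-(benzyloxy)-4,5-dimethoxyphenyl]acetate; 5 4'-methoxyacetophenone
Product: 6 4-[3-(benzyloxy)-4,5-dimethoxyphenyl]-1-(4-methoxyphenyl)butane-1,3-dione
Conditions: 5 (1.3 equiv), NaH (2.5 equiv), THF, 0 to 50 °C; 4 added slowly, reflux; then 1 M HCl
Reagents that add atoms: none
Why: Crossed Claisen condensation, in which the sodium enolate of the methyl ketone is acylated by the ester and the equilibrium is pulled over by deprotonation of the 1,3-diketone, slow addition of the ester to preformed ketone enolate being used to hold back self-condensation of the arylacetate.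

Step 5
Reactants: 6 4-[3-(benzyloxy)-4,5-dimethoxyphenyl]-1-(4-methoxyphenyl)butane-1,3-dione; 7 3-amino-5-methyl-1,2,4-oxadiazole
Product: 8 (Z)-4-[3-(benzyloxy)-4,5-dimethoxyphenyl]-1-(4-methoxyphenyl)-3-[(5-methyl-1,2,4-oxadiazol-3-yl)amino]but-2-en-1-one
Conditions: p-TsOH·H2O (10 mol%), toluene, reflux, Dean–Stark trap
Reagents that add atoms: none
Why: Acid-catalysed enaminone formation with azeotropic removal of water should occur at the benzyl-side carbonyl, which is more electrophilic than the anisoyl carbonyl, and the product is held as the Z isomer by the N–H···O=C hydrogen bond.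

Step 6
Reactants: 8 (Z)-4-[3-(benzyloxy)-4,5-dimethoxyphenyl]-1-(4-methoxyphenyl)-3-[(5-methyl-1,2,4-oxadiazol-3-yl)amino]but-2-en-1-one
Product: 9 N-{5-[3-(benzyloxy)-4,5-dimethoxybenzyl]-4-(4-methoxybenzoyl)-1H-imidazol-2-yl}acetamide
Conditions: KOt-Bu (1.2 equiv), DMF, rt; then AcOH
Reagents that add atoms: none
Why: KOt-Bu removes the N–H proton of the vinylogous amide, and the aza-enolate attacks oxadiazole N2 through its central carbon (the former diketone CH) in an intramolecular substitution at nitrogen with ring oxygen O1 as leaving group; a proton shift then aromatises the first-formed 4H-imidazole and leaves the old C5–O1 unit as the N-acetyl group. This is the Boulton–Katritzky (mononuclear heterocyclic) rearrangement with a C–C–N side chain, of the kind established for enaminones made from 3-amino-1,2,4-oxadiazoles and 1,3-diketones. The imidazole closes in a 5-exo sense: its atoms are N2, C3, the exocyclic nitrogen and the two enaminone carbons, and the breaking N2–O1 bond lies outside the new ring. No stereocentre is formed. The step needs attack through carbon and a fixed placement of the substituents: only the carbon terminus reaches N2 through a five-membered transition state (the carbonyl oxygen would need a seven-membered one), and because the amine was attached at the aliphatic carbonyl in step 5 the aroyl group must end on C4 and the benzyl group on C5. The driving force is the exchange of the weak N–O bond for an aromatic imidazole and an amide carbonyl.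

Step 7
Reactants: 9 N-{5-[3-(benzyloxy)-4,5-dimethoxybenzyl]-4-(4-methoxybenzoyl)-1H-imidazol-2-yl}acetamide
Product: 10 N-{5-[3-(benzyloxy)-4,5-dimethoxybenzyl]-4-(4-methoxybenzoyl)-1-methyl-1H-imidazol-2-yl}acetamide
Conditions: K2CO3 (1.1 equiv), MeI (1.05 equiv), DMF, 0 °C to rt
Reagents that add atoms: iodomethane, CI
Why: SN2 N-methylation of the imidazolide anion, where, as is general for 4(5)-acylimidazoles alkylated under basic conditions, N3 is deactivated inductively and crowded by the coplanar aroyl group so that the methyl group should go to N1, while the less acidic acetamide N–H is spared by limiting base and MeI to about one equivalent.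

Step 8
Reactants: 10 N-{5-[3-(benzyloxy)-4,5-dimethoxybenzyl]-4-(4-methoxybenzoyl)-1-methyl-1H-imidazol-2-yl}acetamide
Product: 11 N-[5-(3-hydroxy-4,5-dimethoxybenzyl)-4-(4-methoxybenzyl)-1-methyl-1H-imidazol-2-yl]acetamide
Conditions: H2 (4 atm), Pd/C (10 wt% Pd), AcOH, HCl (2 equiv), 50 °C; then NaHCO3 (aq)
Reagents that add atoms: none
Why: Palladium-catalysed hydrogenolysis in acid, in which the aryl heteroaryl ketone is reduced through its carbinol, whose benzylic C–O bond is cleaved readily because the cation is stabilised by the 4-methoxyphenyl ring, and the O-benzyl ether is cleaved in the same operation, as known for aroylimidazoles and aryl benzyl ethers.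

Step 9
Reactants: 11 N-[5-(3-hydroxy-4,5-dimethoxybenzyl)-4-(4-methoxybenzyl)-1-methyl-1H-imidazol-2-yl]acetamide
Product: 12 5-{[2-amino-4-(4-methoxybenzyl)-1-methyl-1H-imidazol-5-yl]methyl}-2,3-dimethoxyphenol
Conditions: 3 M HCl (aq), 1,4-dioxane, 90 °C, N2; then NaHCO3 (aq)
Reagents that add atoms: none
Why: Acid hydrolysis of an N-acyl-2-aminoimidazole, an acylguanidine-type amide that is cleaved far more easily than an ordinary amide, while the aryl methyl ethers, the phenol and the benzylic C–C bonds are unaffected.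

Step 10
Reactants: 12 5-{[2-amino-4-(4-methoxybenzyl)-1-methyl-1H-imidazol-5-yl]methyl}-2,3-dimethoxyphenol; 13 1-methylparabanic acid
Product: 15 4-{[5-(3-hydroxy-4,5-dimethoxybenzyl)-4-(4-methoxybenzyl)-1-methyl-1H-imidazol-2-yl]amino}-1-methyl-1H-imidazole-2,5-dione (CNP0321799.0), via O-silylated 1-methylparabanic acid 14 (not isolated)
Conditions: 13 (1.5 equiv), N,O-bis(trimethylsilyl)acetamide (3 equiv), MeCN, 80 °C; solvent removed; 12, toluene, 110 °C; aqueous work-up
Reagents that add atoms: N,O-bis(trimethylsilyl)acetamide, CC(=N[Si](C)(C)C)O[Si](C)(C)C (its silyl group is carried by 14 only and is absent from 15)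
Why: Silyl-mediated condensation (addition–elimination), in which O-silylation turns the C4 carbonyl next to the N–H of 1-methylparabanic acid into an imidate carbon that the exocyclic amine attacks with loss of silanol, the established way to attach this dehydrohydantoin unit to 2-amino-1-methylimidazoles, and any silyl ether formed at the phenol is lost in the aqueous work-up.

Compound list
1 | 3-hydroxy-4,5-dimethoxybenzaldehyde | COc1cc(C=O)cc(O)c1OC | starting material
2 | 3-(benzyloxy)-4,5-dimethoxybenzaldehyde | COc1cc(C=O)cc(OCc2ccccc2)c1OC | intermediate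
3 | 1-(benzyloxy)-2,3-dimethoxy-5-[2-(methylsulfanyl)-2-(methylsulfinyl)ethenyl]benzene (racemic at sulfur, alkene geometry not assigned) | CSC(=Cc1cc(OC)c(OC)c(OCc2ccccc2)c1)S(C)=O | intermediate
4 | methyl 2-[3-(benzyloxy)-4,5-dimethoxyphenyl]acetate | COC(=O)Cc1cc(OC)c(OC)c(OCc2ccccc2)c1 | intermediate
5 | 4'-methoxyacetophenone | COc1ccc(C(C)=O)cc1 | starting material
6 | 4-[3-(benzyloxy)-4,5-dimethoxyphenyl]-1-(4-methoxyphenyl)butane-1,3-dione | COc1ccc(cc1)C(=O)CC(=O)Cc1cc(OCc2ccccc2)c(OC)c(OC)c1 | intermediate
7 | 3-amino-5-methyl-1,2,4-oxadiazole | Cc1nc(N)no1 | starting material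
8 | (Z)-4-[3-(benzyloxy)-4,5-dimethoxyphenyl]-1-(4-methoxyphenyl)-3-[(5-methyl-1,2,4-oxadiazol-3-yl)amino]but-2-en-1-one | COc1ccc(cc1)C(=O)/C=C(/Cc1cc(OCc2ccccc2)c(OC)c(OC)c1)Nc1noc(C)n1 | intermediate
9 | N-{5-[3-(benzyloxy)-4,5-dimethoxybenzyl]-4-(4-methoxybenzoyl)-1H-imidazol-2-yl}acetamide | CC(=O)Nc1nc(C(=O)c2ccc(OC)cc2)c(Cc2cc(OCc3ccccc3)c(OC)c(OC)c2)[nH]1 | intermediate
10 | N-{5-[3-(benzyloxy)-4,5-dimethoxybenzyl]-4-(4-methoxybenzoyl)-1-methyl-1H-imidazol-2-yl}acetamide | CC(=O)Nc1nc(C(=O)c2ccc(OC)cc2)c(Cc2cc(OCc3ccccc3)c(OC)c(OC)c2)n1C | intermediate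
11 | N-[5-(3-hydroxy-4,5-dimethoxybenzyl)-4-(4-methoxybenzyl)-1-methyl-1H-imidazol-2-yl]acetamide | CC(=O)Nc1nc(Cc2ccc(OC)cc2)c(Cc2cc(O)c(OC)c(OC)c2)n1C | intermediate
12 | 5-{[2-amino-4-(4-methoxybenzyl)-1-methyl-1H-imidazol-5-yl]methyl}-2,3-dimethoxyphenol | Nc1nc(Cc2ccc(OC)cc2)c(Cc2cc(O)c(OC)c(OC)c2)n1C | intermediate
13 | 1-methylparabanic acid (1-methylimidazolidine-2,4,5-trione) | CN1C(=O)NC(=O)C1=O | starting material
14 | 1-methyl-4-[(trimethylsilyl)oxy]-1H-imidazole-2,5-dione (O-silylated 1-methylparabanic acid, not isolated) | CN1C(=O)N=C(O[Si](C)(C)C)C1=O | intermediate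
15 | 4-{[5-(3-hydroxy-4,5-dimethoxybenzyl)-4-(4-methoxybenzyl)-1-methyl-1H-imidazol-2-yl]amino}-1-methyl-1H-imidazole-2,5-dione (CNP0321799.0) | COc1ccc(Cc2nc(NC3=NC(=O)N(C)C3=O)n(C)c2Cc2cc(O)c(OC)c(OC)c2)cc1 | target

Total step count: 10
Longest linear sequence: 10 steps (1 to 15); 5, 7 and 13 are used as purchased.

Steps most likely to fail

Step 7 (N-methylation). Methylation may go in part to the ring nitrogen beside the aroyl group, or continue at the acetamide nitrogen. The fallback replaces electronic control by steric control; it sets out from 9 and returns to the route at 11.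
- Reduction with NaBH4 (MeOH, 0 °C) should give the racemic carbinol N-{5-[3-(benzyloxy)-4,5-dimethoxybenzyl]-4-[hydroxy(4-methoxyphenyl)methyl]-1H-imidazol-2-yl}acetamide F1.
- Silylation with tert-butyldimethylsilyl triflate and 2,6-lutidine in CH2Cl2 (N-silyl groups are lost on aqueous NaHCO3 work-up) should give the racemic silyl ether N-{5-[3-(benzyloxy)-4,5-dimethoxybenzyl]-4-[(tert-butyldimethylsilyloxy)(4-methoxyphenyl)methyl]-1H-imidazol-2-yl}acetamide F2.
- The bulky silyloxy(aryl)methyl group now shields N3, so NaH/MeI (THF, 0 °C) should methylate N1 to give N-{5-[3-(benzyloxy)-4,5-dimethoxybenzyl]-4-[(tert-butyldimethylsilyloxy)(4-methoxyphenyl)methyl]-1-methyl-1H-imidazol-2-yl}acetamide F3.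
- Acidic hydrogenolysis under the conditions of step 8 (H2, Pd/C, AcOH, HCl) should then cleave the benzylic C–OSi bond and the benzyl ether together and deliver 11.

Step 4 (crossed Claisen condensation). Proton transfer from the more acidic arylacetate to the ketone enolate may lead to self-condensation of the ester. The fallback is an aldol addition followed by oxidation; it sets out from 4 (with 5) and returns at 6.
- Reduction of 4 with i-Bu2AlH (1.05 equiv, CH2Cl2, –78 °C) should give 2-[3-(benzyloxy)-4,5-dimethoxyphenyl]acetaldehyde F6.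
- The crude aldehyde is added at –78 °C to the lithium enolate of 5 (LiN(i-Pr)2, THF), where carbonyl addition outruns proton transfer, to give racemic 4-[3-(benzyloxy)-4,5-dimethoxyphenyl]-3-hydroxy-1-(4-methoxyphenyl)butan-1-one F7.
- Oxidation with Dess–Martin periodinane (CH2Cl2, rt) should give diketone 6.

Step 8 (hydrogenolytic deoxygenation). The reduction may stall at the carbinol, or the basic heterocycle may slow the catalyst so that the ketone survives. The fallback is a stepwise ionic deoxygenation; it sets out from 10 and returns at 11.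
- NaBH4 (MeOH/THF, 0 °C to rt) should give the racemic carbinol N-{5-[3-(benzyloxy)-4,5-dimethoxybenzyl]-4-[hydroxy(4-methoxyphenyl)methyl]-1-methyl-1H-imidazol-2-yl}acetamide F4.
- Et3SiH/CF3CO2H (CH2Cl2, rt) should reduce the derived benzylic cation to N-{5-[3-(benzyloxy)-4,5-dimethoxybenzyl]-4-(4-methoxybenzyl)-1-methyl-1H-imidazol-2-yl}acetamide F5.
- Neutral hydrogenolysis (H2, Pd/C, EtOH, rt) should remove the benzyl ether to give 11.

Further compounds
F1 | step 7 | N-{5-[3-(benzyloxy)-4,5-dimethoxybenzyl]-4-[hydroxy(4-methoxyphenyl)methyl]-1H-imidazol-2-yl}acetamide (racemic) | CC(=O)Nc1nc(C(O)c2ccc(OC)cc2)c(Cc2cc(OCc3ccccc3)c(OC)c(OC)c2)[nH]1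
F2 | step 7 | N-{5-[3-(benzyloxy)-4,5-dimethoxybenzyl]-4-[(tert-butyldimethylsilyloxy)(4-methoxyphenyl)methyl]-1H-imidazol-2-yl}acetamide (racemic) | CC(=O)Nc1nc(C(O[Si](C)(C)C(C)(C)C)c2ccc(OC)cc2)c(Cc2cc(OCc3ccccc3)c(OC)c(OC)c2)[nH]1
F3 | step 7 | N-{5-[3-(benzyloxy)-4,5-dimethoxybenzyl]-4-[(tert-butyldimethylsilyloxy)(4-methoxyphenyl)methyl]-1-methyl-1H-imidazol-2-yl}acetamide (racemic) | CC(=O)Nc1nc(C(O[Si](C)(C)C(C)(C)C)c2ccc(OC)cc2)c(Cc2cc(OCc3ccccc3)c(OC)c(OC)c2)n1C
F4 | step 8 | N-{5-[3-(benzyloxy)-4,5-dimethoxybenzyl]-4-[hydroxy(4-methoxyphenyl)methyl]-1-methyl-1H-imidazol-2-yl}acetamide (racemic) | CC(=O)Nc1nc(C(O)c2ccc(OC)cc2)c(Cc2cc(OCc3ccccc3)c(OC)c(OC)c2)n1C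
F5 | step 8 | N-{5-[3-(benzyloxy)-4,5-dimethoxybenzyl]-4-(4-methoxybenzyl)-1-methyl-1H-imidazol-2-yl}acetamide | CC(=O)Nc1nc(Cc2ccc(OC)cc2)c(Cc2cc(OCc3ccccc3)c(OC)c(OC)c2)n1C
F6 | step 4 | 2-[3-(benzyloxy)-4,5-dimethoxyphenyl]acetaldehyde | O=CCc1cc(OC)c(OC)c(OCc2ccccc2)c1
F7 | step 4 | 4-[3-(benzyloxy)-4,5-dimethoxyphenyl]-3-hydroxy-1-(4-methoxyphenyl)butan-1-one (racemic) | COc1ccc(cc1)C(=O)CC(O)Cc1cc(OCc2ccccc2)c(OC)c(OC)c1
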